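**Strategy.** The dimethylpyran ring of the chroman (O1, C2, C3, C4, C4a, C8a) is disconnected to a tertiary propargyl ether on the 4'-oxygen of a preformed 3'-bromoflavone. Heating triggers a propargyl Claisen shift, a hydrogen shift and an oxa-6π electrocyclisation, which move the five-carbon unit from O1 to C4a and close the ring as a 2H-chromene in one operation. The step exploits the fact that O1 sits on C8a, whose second ortho carbon (C8, the future biaryl carbon) is blocked, here by bromine. That bromine then serves a Suzuki union with an 8-iodoapigenin ether, and a single hydrogenation saturates C3–C4 and frees all five phenols.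

Key step: step 6

Assumption: the target has no stereocentre and its biaryl axis is drawn without configuration, so the axis is treated as stereochemically undefined and no stereocontrol is planned.

Locants: chroman/chromene numbering (O1, C2, C3, C4, C4a, C5–C8, C8a) is used for the dimethylpyran unit; primed locants refer to the 2-aryl ring (ring B) of the flavone before that ring is annulated.

**Step 1**
Reactants: 1 apigenin
Product: 2 5,7-bis(benzyloxy)-2-[4-(benzyloxy)phenyl]-4H-chromen-4-one
Conditions: BnBr (excess), K2CO3, DMF, 80 °C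
Reagents that add atoms: benzyl bromide, BrCc1ccccc1
Why: Williamson etherification of all three phenols; excess reagent and heat are used because the 5-OH is hydrogen-bonded to the C4 carbonyl and should react last.

**Step 2**
Reactants: 2 5,7-bis(benzyloxy)-2-[4-(benzyloxy)phenyl]-4H-chromen-4-one
Product: 3 5,7-bis(benzyloxy)-2-[4-(benzyloxy)phenyl]-8-iodo-4H-chromen-4-one
Conditions: NIS, TFA (cat.), MeCN/CH2Cl2, 0 °C to rt, dark
Reagents that add atoms: N-iodosuccinimide, O=C1CCC(=O)N1I
Why: Electrophilic aromatic iodination of the dialkoxy ring A; in 5-O-alkylated 5,7-dioxygenated flavones substitution should go to C8, which is less hindered than C6 between the two benzyloxy groups, while ring B and the benzyl rings are far less reactive.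

**Step 3**
Reactants: 4 1-[2,4-bis(benzyloxy)-6-hydroxyphenyl]ethan-1-one; 5 3-bromo-4-hydroxybenzaldehyde
Product: 6 (E)-1-[2,4-bis(benzyloxy)-6-hydroxyphenyl]-3-(3-bromo-4-hydroxyphenyl)prop-2-en-1-one
Conditions: KOH (50% aq), EtOH, rt to 50 °C; HCl (aq) work-up
Reagents that add atoms: none
Why: Claisen–Schmidt aldol condensation, in which excess base carries the aldehyde through as its phenoxide and the E-enone should result as the thermodynamic product of the dehydration.

**Step 4**
Reactants: 6 (E)-1-[2,4-bis(benzyloxy)-6-hydroxyphenyl]-3-(3-bromo-4-hydroxyphenyl)prop-2-en-1-one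
Product: 7 5,7-bis(benzyloxy)-2-(3-bromo-4-hydroxyphenyl)-4H-chromen-4-one
Conditions: I2 (10 mol%), DMSO, 120 °C
Reagents that add atoms: none
Why: Iodine/DMSO oxidative cyclisation of a 2'-hydroxychalcone (oxa-Michael closure, α-iodination and loss of HI, with DMSO re-oxidising HI) closes the pyranone ring through the only free ring A hydroxyl and should tolerate the benzyl ethers and the free ring B phenol.

**Step 5**
Reactants: 7 5,7-bis(benzyloxy)-2-(3-bromo-4-hydroxyphenyl)-4H-chromen-4-one; 8 3-chloro-3-methylbut-1-yne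
Product: 9 5,7-bis(benzyloxy)-2-{3-bromo-4-[(2-methylbut-3-yn-2-yl)oxy]phenyl}-4H-chromen-4-one
Conditions: DBU, CuCl2·2H2O (1 mol%), MeCN/DMF, 0 °C to rt
Reagents that add atoms: none
Why: Copper-catalysed O-alkylation of a phenol with a tertiary propargylic chloride, a reaction that suits acidic, electron-poor phenols such as this one, and the 4'-OH is the only free hydroxyl.

**Step 6**
Reactants: 9 5,7-bis(benzyloxy)-2-{3-bromo-4-[(2-methylbut-3-yn-2-yl)oxy]phenyl}-4H-chromen-4-one
Product: 13 5,7-bis(benzyloxy)-2-(8-bromo-2,2-dimethyl-2H-chromen-6-yl)-4H-chromen-4-one, via allenyl cyclohexadienone 10 (not isolated), via ortho-allenylphenol 11 (not isolated), via ortho-quinone methide 12 (not isolated)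
Conditions: PhNEt2, 185 °C, argon
Reagents that add atoms: none
Why: On heating, the aryl 1,1-dimethylpropargyl ether should undergo a [3,3]-sigmatropic propargyl Claisen shift to the free ortho carbon C5' to give dienone 10, which enolises to allenylphenol 11; a 1,5-hydrogen shift then gives the Z ortho-quinone methide 12, whose oxa-6π electrocyclisation forms the O1–C2 bond. The closest known reaction type is the thermal rearrangement of aryl propargyl ethers to 2,2-dimethyl-2H-chromenes, which is most reliable for phenols with a para acceptor group, as here. The one ring closed is the pyran ring, formed by a thermal disrotatory 6π electrocyclisation of the 1-oxatriene, all six ring atoms coming from that triene. No stereocentre is created, since C2 carries two methyl groups. The selectivity needed is C–C bond formation at C5' of ring B and not at the more nucleophilic C6 or C8 of ring A or at the other ortho carbon; intramolecular delivery through the ether oxygen secures the first and the bromine at C3' the second. The gem-dimethyl group and the base-free, amine-buffered medium should favour the chromene over a benzofuran.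

**Step 7**
Reactants: 13 5,7-bis(benzyloxy)-2-(8-bromo-2,2-dimethyl-2H-chromen-6-yl)-4H-chromen-4-one
Product: 14 5,7-bis(benzyloxy)-2-[2,2-dimethyl-8-(4,4,5,5-tetramethyl-1,3,2-dioxaborolan-2-yl)-2H-chromen-6-yl]-4H-chromen-4-one
Conditions: B2pin2, Pd(dppf)Cl2 (5 mol%), KOAc, 1,4-dioxane, 90 °C
Reagents that add atoms: bis(pinacolato)diboron, CC1(C)OB(OC1(C)C)B1OC(C)(C)C(C)(C)O1
Why: Miyaura borylation of the aryl bromide, in which the weak acetate base suppresses homocoupling and the chromene alkene, chromone and benzyl ethers should be inert.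

**Step 8**
Reactants: 14 5,7-bis(benzyloxy)-2-[2,2-dimethyl-8-(4,4,5,5-tetramethyl-1,3,2-dioxaborolan-2-yl)-2H-chromen-6-yl]-4H-chromen-4-one; 3 5,7-bis(benzyloxy)-2-[4-(benzyloxy)phenyl]-8-iodo-4H-chromen-4-one
Product: 15 5,7-bis(benzyloxy)-8-{6-[5,7-bis(benzyloxy)-4-oxo-4H-chromen-2-yl]-2,2-dimethyl-2H-chromen-8-yl}-2-[4-(benzyloxy)phenyl]-4H-chromen-4-one
Conditions: Pd(OAc)2 (5 mol%), SPhos (10 mol%), K3PO4, toluene/H2O (10:1), 90 °C
Reagents that add atoms: none
Why: Suzuki–Miyaura coupling with a bulky electron-rich biarylphosphine for a biaryl bond flanked by three ortho substituents; boron is placed on the less hindered chromene partner and iodine on the doubly flanked C8 to limit protodeboronation.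

**Step 9**
Reactants: 15 5,7-bis(benzyloxy)-8-{6-[5,7-bis(benzyloxy)-4-oxo-4H-chromen-2-yl]-2,2-dimethyl-2H-chromen-8-yl}-2-[4-(benzyloxy)phenyl]-4H-chromen-4-one
Product: 16 8-[6-(5,7-dihydroxy-4-oxo-4H-chromen-2-yl)-2,2-dimethyl-3,4-dihydro-2H-chromen-8-yl]-5,7-dihydroxy-2-(4-hydroxyphenyl)-4H-chromen-4-one (target)
Conditions: H2 (1 atm), 10% Pd/C, THF/MeOH, rt
Reagents that add atoms: none
Why: Heterogeneous hydrogenation should saturate the cis-disubstituted styrene-type C3–C4 double bond of the chromene and hydrogenolyse the five benzyl aryl ethers in the same operation, while the vinylogous-ester C2–C3 double bonds of the two chromones reduce much more slowly at atmospheric pressure.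

**Compound list**

1 | apigenin | O=c1cc(-c2ccc(O)cc2)oc2cc(O)cc(O)c12 | starting material
2 | 5,7-bis(benzyloxy)-2-[4-(benzyloxy)phenyl]-4H-chromen-4-one | O=c1cc(-c2ccc(OCc3ccccc3)cc2)oc2cc(OCc3ccccc3)cc(OCc3ccccc3)c12 | intermediate
3 | 5,7-bis(benzyloxy)-2-[4-(benzyloxy)phenyl]-8-iodo-4H-chromen-4-one | O=c1cc(-c2ccc(OCc3ccccc3)cc2)oc2c(I)c(OCc3ccccc3)cc(OCc3ccccc3)c12 | intermediate
4 | 1-[2,4-bis(benzyloxy)-6-hydroxyphenyl]ethan-1-one | CC(=O)c1c(O)cc(OCc2ccccc2)cc1OCc1ccccc1 | starting material
5 | 3-bromo-4-hydroxybenzaldehyde | O=Cc1ccc(O)c(Br)c1 | starting material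
6 | (E)-1-[2,4-bis(benzyloxy)-6-hydroxyphenyl]-3-(3-bromo-4-hydroxyphenyl)prop-2-en-1-one | O=C(/C=C/c1ccc(O)c(Br)c1)c1c(O)cc(OCc2ccccc2)cc1OCc1ccccc1 | intermediate
7 | 5,7-bis(benzyloxy)-2-(3-bromo-4-hydroxyphenyl)-4H-chromen-4-one | O=c1cc(-c2ccc(O)c(Br)c2)oc2cc(OCc3ccccc3)cc(OCc3ccccc3)c12 | intermediate
8 | 3-chloro-3-methylbut-1-yne | CC(C)(Cl)C#C | starting material
9 | 5,7-bis(benzyloxy)-2-{3-bromo-4-[(2-methylbut-3-yn-2-yl)oxy]phenyl}-4H-chromen-4-one | CC(C)(C#C)Oc1ccc(-c2cc(=O)c3c(OCc4ccccc4)cc(OCc4ccccc4)cc3o2)cc1Br | intermediate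
10 | 5,7-bis(benzyloxy)-2-[5-bromo-3-(3-methylbuta-1,2-dien-1-yl)-4-oxocyclohexa-1,5-dien-1-yl]-4H-chromen-4-one (allenyl cyclohexadienone, not isolated) | CC(C)=C=CC1C=C(-c2cc(=O)c3c(OCc4ccccc4)cc(OCc4ccccc4)cc3o2)C=C(Br)C1=O | intermediate
11 | 5,7-bis(benzyloxy)-2-[3-bromo-4-hydroxy-5-(3-methylbuta-1,2-dien-1-yl)phenyl]-4H-chromen-4-one (ortho-allenylphenol, not isolated) | CC(C)=C=Cc1cc(-c2cc(=O)c3c(OCc4ccccc4)cc(OCc4ccccc4)cc3o2)cc(Br)c1O | intermediate
12 | 5,7-bis(benzyloxy)-2-[(3Z)-5-bromo-3-(3-methylbut-2-en-1-ylidene)-4-oxocyclohexa-1,5-dien-1-yl]-4H-chromen-4-one (ortho-quinone methide, not isolated) | CC(C)=C/C=C1\C(=O)C(Br)=CC(-c2cc(=O)c3c(OCc4ccccc4)cc(OCc4ccccc4)cc3o2)=C1 | intermediate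
13 | 5,7-bis(benzyloxy)-2-(8-bromo-2,2-dimethyl-2H-chromen-6-yl)-4H-chromen-4-one | CC1(C)C=Cc2cc(-c3cc(=O)c4c(OCc5ccccc5)cc(OCc5ccccc5)cc4o3)cc(Br)c2O1 | intermediate
14 | 5,7-bis(benzyloxy)-2-[2,2-dimethyl-8-(4,4,5,5-tetramethyl-1,3,2-dioxaborolan-2-yl)-2H-chromen-6-yl]-4H-chromen-4-one | CC1(C)C=Cc2cc(-c3cc(=O)c4c(OCc5ccccc5)cc(OCc5ccccc5)cc4o3)cc(B3OC(C)(C)C(C)(C)O3)c2O1 | intermediate
15 | 5,7-bis(benzyloxy)-8-{6-[5,7-bis(benzyloxy)-4-oxo-4H-chromen-2-yl]-2,2-dimethyl-2H-chromen-8-yl}-2-[4-(benzyloxy)phenyl]-4H-chromen-4-one | CC1(C)C=Cc2cc(-c3cc(=O)c4c(OCc5ccccc5)cc(OCc5ccccc5)cc4o3)cc(-c3c(OCc4ccccc4)cc(OCc4ccccc4)c4c(=O)cc(-c5ccc(OCc6ccccc6)cc5)oc34)c2O1 | intermediate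
16 | 8-[6-(5,7-dihydroxy-4-oxo-4H-chromen-2-yl)-2,2-dimethyl-3,4-dihydro-2H-chromen-8-yl]-5,7-dihydroxy-2-(4-hydroxyphenyl)-4H-chromen-4-one | CC1(C)CCc2cc(-c3cc(=O)c4c(O)cc(O)cc4o3)cc(-c3c(O)cc(O)c4c(=O)cc(-c5ccc(O)cc5)oc34)c2O1 | target

**Total step count:** 9 steps.
**Longest linear sequence:** 7 steps (steps 3 to 9, from 4 and 5 to 16).

**Steps most likely to fail**

1. Step 8 (Suzuki coupling). Transmetalation and reductive elimination at a biaryl bond with three ortho substituents may be slow enough for protodeboronation of the boronate to take over. Fallback: a base-free Stille union instead. It sets out from bromide 13, which would be stannylated with hexamethylditin (Pd(PPh3)4, toluene, 100 °C) to give 5,7-bis(benzyloxy)-2-[2,2-dimethyl-8-(trimethylstannyl)-2H-chromen-6-yl]-4H-chromen-4-one F1. Copper-assisted Stille coupling of F1 with iodide 3 (Pd(PPh3)4, CuI, DMF, 90 °C) should then return to the route at 15.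

2. Step 9 (global hydrogenation). Over-reduction of the chromone C2–C3 double bonds, or stalling of the hydrogenolysis through catalyst poisoning by the emerging polyphenol, may spoil the last step. Fallback: separate the two tasks and avoid a metal catalyst. It sets out from 15, whose chromene double bond alone would be reduced with diimide (TsNHNH2, NaOAc, aqueous DME, reflux) to give 5,7-bis(benzyloxy)-8-{6-[5,7-bis(benzyloxy)-4-oxo-4H-chromen-2-yl]-2,2-dimethyl-3,4-dihydro-2H-chromen-8-yl}-2-[4-(benzyloxy)phenyl]-4H-chromen-4-one F2. Lewis-acid debenzylation of F2 (BCl3, pentamethylbenzene as cation scavenger, CH2Cl2, −78 °C) should then return to the route at 16.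

3. Step 6 (key step). At 185 °C, ionisation of the tertiary propargyl ether back to phenol 7 or unselective thermal decomposition may compete with the sigmatropic shift. Fallback: reach the same ortho-quinone methide by condensation instead of rearrangement, which also bypasses step 5. It sets out from phenol 7, which would be heated with 3-methylbut-2-enal, phenylboronic acid and propionic acid in toluene with removal of water. The boron-templated, ortho-specific hydroxyalkylation should give 5,7-bis(benzyloxy)-2-[8-bromo-4-(2-methylprop-1-en-1-yl)-2-phenyl-4H-1,3,2-benzodioxaborinin-6-yl]-4H-chromen-4-one F3. Thermal fragmentation of F3 in the same flask should give ortho-quinone methide 12, which electrocyclises and returns to the route at 13.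

**Further compounds**

F1 | step 8 | 5,7-bis(benzyloxy)-2-[2,2-dimethyl-8-(trimethylstannyl)-2H-chromen-6-yl]-4H-chromen-4-one | CC1(C)C=Cc2cc(-c3cc(=O)c4c(OCc5ccccc5)cc(OCc5ccccc5)cc4o3)cc([Sn](C)(C)C)c2O1
F2 | step 9 | 5,7-bis(benzyloxy)-8-{6-[5,7-bis(benzyloxy)-4-oxo-4H-chromen-2-yl]-2,2-dimethyl-3,4-dihydro-2H-chromen-8-yl}-2-[4-(benzyloxy)phenyl]-4H-chromen-4-one | CC1(C)CCc2cc(-c3cc(=O)c4c(OCc5ccccc5)cc(OCc5ccccc5)cc4o3)cc(-c3c(OCc4ccccc4)cc(OCc4ccccc4)c4c(=O)cc(-c5ccc(OCc6ccccc6)cc5)oc34)c2O1
F3 | step 6 | 5,7-bis(benzyloxy)-2-[8-bromo-4-(2-methylprop-1-en-1-yl)-2-phenyl-4H-1,3,2-benzodioxaborinin-6-yl]-4H-chromen-4-one | CC(C)=CC1OB(c2ccccc2)Oc2c(Br)cc(-c3cc(=O)c4c(OCc5ccccc5)cc(OCc5ccccc5)cc4o3)cc12
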